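**Retrosynthetic overview**

- The quinone is unmasked last from a 1,4-dimethoxynaphthalene. Both rings (benzo ring A and quinone carbocycle B) are bought together in menadione, so no ring is formed anywhere in the route.
- Key disconnection: the C5–C6 single bond of the side chain (C1 = ring-bound CH2, C32 = chain end). The enabling feature is the trisubstituted alkene C6=C7: C6 carries H and the C5 methylene, C7 carries a CH3 cis to C5. This is the pattern left by syn methylmetalation of a terminal alkyne C6≡C7, and C5 is a plain primary homoallylic carbon. One operation therefore unites a C33 terminal alkyne, Me3Al and a C17 homoallylic iodide, creating C7–CH3, C5–C6 and the 6E geometry.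
- Tail alkyne: geranylgeraniol is propargylated at C1, oxidised at its terminal (E)-methyl group, and joined by copper catalysis to the Grignard reagent of (S)-citronellyl bromide, the source of C27.
- Head iodide: menadione is reductively methylated and chloromethylated; methylalumination of a butynyl silyl ether with nickel-catalysed benzylic coupling sets the 2E alkene; desilylation and iodination follow.

Key step: step 12

Assumption: commercial all-E geranylgeraniol and (S)-(+)-citronellyl bromide of high enantiomeric purity are used. The S centre of the bromide becomes C27 of the target, named R there only because the CIP ranking of its two chain substituents changes once bromine is replaced by carbon.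

**Route**

Step 1
Reactants: 1 (2E,6E,10E)-geranylgeraniol
Product: 2 (2E,6E,10E)-1-bromo-3,7,11,15-tetramethylhexadeca-2,6,10,14-tetraene (geranylgeranyl bromide)
Conditions: PBr3 (0.4 equiv), Et2O, 0 °C; used crude
Reagents that add atoms: phosphorus tribromide, BrP(Br)Br
Why: Primary allylic alcohols of the farnesol type should be converted by PBr3 at 0 °C into the primary bromides by SN2 displacement of the bromophosphite, without allylic transposition or loss of the 2E geometry.

Step 2
Reactants: 2 geranylgeranyl bromide; 3 1-(trimethylsilyl)propyne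
Product: 5 trimethyl[(5E,9E,13E)-6,10,14,18-tetramethylnonadeca-5,9,13,17-tetraen-1-yn-1-yl]silane, via 3-(trimethylsilyl)prop-2-ynyllithium 4 (not isolated)
Conditions: 3, n-BuLi, THF, −78 °C; then 2, −78 to −20 °C
Reagents that add atoms: none
Why: The propargylic lithium reagent from 3 should alkylate the primary allylic bromide at its CH2 terminus by SN2 (the silyl group disfavours the allenyl mode), giving the 1,5-enyne with the neighbouring E alkene untouched.

Step 3
Reactants: 5 silylated C23 enyne
Product: 6 (2E,6E,10E,14E)-2,6,10,14-tetramethyl-19-(trimethylsilyl)nonadeca-2,6,10,14-tetraen-18-yn-1-ol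
Conditions: SeO2 (0.3 equiv), t-BuOOH, salicylic acid (cat.), CH2Cl2, 0 °C to rt, stopped at partial conversion with recovery of 5
Reagents that add atoms: selenium dioxide, O=[Se]=O (catalytic oxygen carrier); tert-butyl hydroperoxide, CC(C)(C)OO (terminal oxygen source)
Why: Riley oxidation (ene reaction followed by [2,3]-sigmatropic shift) should attack the most accessible terminal isopropylidene unit and, through the geometry of the [2,3] shift, oxidise only the methyl group trans to the chain to give the E allylic alcohol, the silylalkyne being a much poorer ene partner.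

Step 4
Reactants: 6 terminal allylic alcohol
Product: 7 [(5E,9E,13E,17E)-19-bromo-6,10,14,18-tetramethylnonadeca-5,9,13,17-tetraen-1-yn-1-yl]trimethylsilane
Conditions: CBr4, PPh3, CH2Cl2, −20 to 0 °C
Reagents that add atoms: carbon tetrabromide, BrC(Br)(Br)Br
Why: In the Appel reaction bromide displaces the alkoxyphosphonium ion by SN2 under neutral conditions, which should give the primary allylic bromide with the 17E geometry retained.

Step 5
Reactants: 7 allylic bromide; 8 (S)-(+)-citronellyl bromide, (6S)-8-bromo-2,6-dimethyloct-2-ene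
Product: 10 trimethyl[(5E,9E,13E,17E,22R)-6,10,14,18,22,26-hexamethylheptacosa-5,9,13,17,25-pentaen-1-yn-1-yl]silane, via (S)-citronellylmagnesium bromide 9 (not isolated)
Conditions: 8, Mg, THF, rt; then 7, Li2CuCl4 (5 mol %), THF, −78 to 0 °C
Reagents that add atoms: none
Why: Li2CuCl4-catalysed coupling of a primary alkyl Grignard reagent with a primary allylic bromide in THF should proceed by direct (α) substitution with retention of the alkene geometry, and the stereocentre, two carbons away from the magnesium-bearing carbon, is carried over unchanged from 8.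

Step 6
Reactants: 10 silylated C33 enyne
Product: 11 (5E,9E,13E,17E,22R)-6,10,14,18,22,26-hexamethylheptacosa-5,9,13,17,25-pentaen-1-yne
Conditions: K2CO3 (cat.), MeOH/THF, rt
Reagents that add atoms: none
Why: Methoxide-catalysed methanolysis of the C(sp)–Si bond should release the terminal alkyne without touching the skipped polyene or the stereocentre.

Step 7
Reactants: 12 menadione (2-methylnaphthalene-1,4-dione)
Product: 14 1,4-dimethoxy-2-methylnaphthalene, via menadiol 13 (not isolated)
Conditions: Na2S2O4, Bu4NBr (cat.), THF/H2O, rt; then aq. KOH, Me2SO4, rt, under N2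
Reagents that add atoms: dimethyl sulfate, COS(=O)(=O)OC
Why: Dithionite reduces the quinone to the hydroquinone, whose dianion should be O-methylated twice by dimethyl sulfate (Williamson ether synthesis) before it can re-oxidise.

Step 8
Reactants: 14 1,4-dimethoxy-2-methylnaphthalene
Product: 15 2-(chloromethyl)-1,4-dimethoxy-3-methylnaphthalene
Conditions: (CH2O)n, conc. HCl, AcOH, rt to 50 °C
Reagents that add atoms: formaldehyde (as paraformaldehyde), C=O; hydrogen chloride, Cl
Why: In the Blanc chloromethylation the only free position of the electron-rich substituted ring (C3, ortho to a methoxy group) should be attacked by protonated formaldehyde, and the benzylic alcohol is converted into the chloride by HCl.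

Step 9
Reactants: 15 benzylic chloride; 16 tert-butyl(but-3-yn-1-yloxy)dimethylsilane
Product: 18 tert-butyl{[(3E)-5-(1,4-dimethoxy-3-methylnaphthalen-2-yl)-3-methylpent-3-en-1-yl]oxy}dimethylsilane, via C5 alkenyldimethylalane 17 (not isolated)
Conditions: 16, Me3Al, Cp2ZrCl2 (25 mol %), CH2Cl2, 0 °C to rt; volatiles off; then 15, NiCl2(PPh3)2 (5 mol %)/n-BuLi (10 mol %), THF, rt
Reagents that add atoms: trimethylaluminium, C[Al](C)C
Why: Zirconium-catalysed syn methylalumination (Negishi carboalumination) places CH3 on the internal and aluminium on the terminal alkyne carbon, and the alkenylalane should couple with the benzylic chloride under zerovalent nickel catalysis with retention, so the new trisubstituted alkene is formed as the E isomer.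

Step 10
Reactants: 18 silyl ether
Product: 19 (3E)-5-(1,4-dimethoxy-3-methylnaphthalen-2-yl)-3-methylpent-3-en-1-ol
Conditions: Bu4NF, THF, 0 °C to rt
Reagents that add atoms: none
Why: Fluoride should cleave the Si–O bond of the primary silyl ether (strong Si–F bond) and leave the aryl methyl ethers and the alkene untouched.

Step 11
Reactants: 19 homoallylic alcohol
Product: 20 2-[(2E)-5-iodo-3-methylpent-2-en-1-yl]-1,4-dimethoxy-3-methylnaphthalene
Conditions: I2, PPh3, imidazole, CH2Cl2, 0 °C
Reagents that add atoms: iodine, II
Why: In this Appel-type iodination iodide displaces the alkoxyphosphonium ion at the primary carbon by SN2, and the homoallylic position excludes allylic scrambling.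

Step 12
Reactants: 11 C33 terminal alkyne; 20 C17 homoallylic iodide
Product: 23 2-[(2E,6E,10E,14E,18E,22E,27R)-3,7,11,15,19,23,27,31-octamethyldotriaconta-2,6,10,14,18,22,30-heptaen-1-yl]-1,4-dimethoxy-3-methylnaphthalene, via C34 alkenyldimethylalane 21 (not isolated), via C34 alkenylzinc bromide 22 (not isolated)
Conditions: 11, Me3Al (2 equiv), Cp2ZrCl2 (20 mol %), CH2Cl2, 0 °C to rt; volatiles off; ZnBr2 (1.1 equiv), THF, 0 °C; then 20 (1.3 equiv), Pd2(dba)3 (2 mol %), PCyp3 (tricyclopentylphosphine, 8 mol %), N-methylimidazole, THF/NMP, 80 °C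
Reagents that add atoms: trimethylaluminium, C[Al](C)C
Why: Me3Al activated by Cp2ZrCl2 adds CH3 and aluminium syn across the terminal alkyne of 11 (CH3 to the internal carbon C7, aluminium to C6), ZnBr2 takes over the alkenyl group, and a zerovalent palladium–PCyp3 catalyst inserts into the primary C–I bond of 20 by SN2-type oxidative addition, receives the alkenyl group from 22 and forms the C5–C6 bond by reductive elimination with retention at C6, so that three components are united in one flask. The closest known reaction types are the one-pot methylalumination/cross-coupling of terminal alkynes (Negishi carboalumination followed by nickel- or palladium-catalysed coupling of the alkenylalane, with zinc salts as transmetalation shuttle) and the Negishi coupling of alkenylzinc halides with unactivated, β-hydrogen-bearing primary alkyl iodides under Pd2(dba)3/PCyp3/N-methylimidazole. No ring is closed and no stereocentre is created; the only new stereo-element is the 6E double bond, which is fixed by the syn carbometalation (CH3 and metal cis) and kept through the aluminium-to-zinc and zinc-to-palladium transfers, while C27 and the five existing E alkenes are remote spectators. The step needs (a) regio- and chemoselective methylmetalation of the alkyne, secured because trisubstituted alkenes are inert to Me3Al/Cp2ZrCl2 at room temperature and a terminal alkyne places aluminium on its unsubstituted carbon, (b) alkenyl instead of methyl transfer, secured by stripping excess Me3Al before zinc is added and by the faster transfer of sp2 carbon, and (c) reductive elimination faster than β-hydride elimination of the homoallylpalladium intermediate, secured by the bulky electron-rich trialkylphosphine.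

Step 13
Reactants: 23 dimethoxynaphthalene precursor
Product: 24 2-[(2E,6E,10E,14E,18E,22E,27R)-3,7,11,15,19,23,27,31-octamethyldotriaconta-2,6,10,14,18,22,30-heptaen-1-yl]-3-methylnaphthalene-1,4-dione (target)
Conditions: (NH4)2Ce(NO3)6 (2.5 equiv), MeCN/H2O/CH2Cl2, 0 °C
Reagents that add atoms: water, O
Why: Oxidative demethylation of a 1,4-dimethoxyarene by tetravalent cerium (two one-electron oxidations, water adding at the two ipso carbons and methanol leaving) should give the para-quinone at 0 °C without attack on the isolated alkenes or the remote stereocentre.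

**Compound list**

1 | (2E,6E,10E)-geranylgeraniol | CC(C)=CCC/C(C)=C/CC/C(C)=C/CC/C(C)=C/CO | starting material
2 | (2E,6E,10E)-geranylgeranyl bromide | CC(C)=CCC/C(C)=C/CC/C(C)=C/CC/C(C)=C/CBr | intermediate
3 | 1-(trimethylsilyl)propyne | CC#C[Si](C)(C)C | starting material
4 | 3-(trimethylsilyl)prop-2-ynyllithium | [Li]CC#C[Si](C)(C)C | intermediate
5 | trimethyl[(5E,9E,13E)-6,10,14,18-tetramethylnonadeca-5,9,13,17-tetraen-1-yn-1-yl]silane | CC(C)=CCC/C(C)=C/CC/C(C)=C/CC/C(C)=C/CCC#C[Si](C)(C)C | intermediate
6 | (2E,6E,10E,14E)-2,6,10,14-tetramethyl-19-(trimethylsilyl)nonadeca-2,6,10,14-tetraen-18-yn-1-ol | OC/C(C)=C/CC/C(C)=C/CC/C(C)=C/CC/C(C)=C/CCC#C[Si](C)(C)C | intermediate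
7 | [(5E,9E,13E,17E)-19-bromo-6,10,14,18-tetramethylnonadeca-5,9,13,17-tetraen-1-yn-1-yl]trimethylsilane | BrC/C(C)=C/CC/C(C)=C/CC/C(C)=C/CC/C(C)=C/CCC#C[Si](C)(C)C | intermediate
8 | (S)-(+)-citronellyl bromide, (6S)-8-bromo-2,6-dimethyloct-2-ene | CC(C)=CCC[C@H](C)CCBr | starting material
9 | (S)-citronellylmagnesium bromide | CC(C)=CCC[C@H](C)CC[Mg]Br | intermediate
10 | trimethyl[(5E,9E,13E,17E,22R)-6,10,14,18,22,26-hexamethylheptacosa-5,9,13,17,25-pentaen-1-yn-1-yl]silane | CC(C)=CCC[C@H](C)CCC/C(C)=C/CC/C(C)=C/CC/C(C)=C/CC/C(C)=C/CCC#C[Si](C)(C)C | intermediate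
11 | (5E,9E,13E,17E,22R)-6,10,14,18,22,26-hexamethylheptacosa-5,9,13,17,25-pentaen-1-yne | CC(C)=CCC[C@H](C)CCC/C(C)=C/CC/C(C)=C/CC/C(C)=C/CC/C(C)=C/CCC#C | intermediate
12 | menadione, 2-methylnaphthalene-1,4-dione | CC1=CC(=O)c2ccccc2C1=O | starting material
13 | menadiol, 2-methylnaphthalene-1,4-diol | Cc1cc(O)c2ccccc2c1O | intermediate
14 | 1,4-dimethoxy-2-methylnaphthalene | COc1cc(C)c(OC)c2ccccc12 | intermediate
15 | 2-(chloromethyl)-1,4-dimethoxy-3-methylnaphthalene | COc1c(C)c(CCl)c(OC)c2ccccc12 | intermediate
16 | tert-butyl(but-3-yn-1-yloxy)dimethylsilane | C#CCCO[Si](C)(C)C(C)(C)C | starting material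
17 | dimethyl[(1E)-4-{[tert-butyl(dimethyl)silyl]oxy}-2-methylbut-1-en-1-yl]alumane | C[Al](C)/C=C(\C)CCO[Si](C)(C)C(C)(C)C | intermediate
18 | tert-butyl{[(3E)-5-(1,4-dimethoxy-3-methylnaphthalen-2-yl)-3-methylpent-3-en-1-yl]oxy}dimethylsilane | COc1c(C)c(C/C=C(\C)CCO[Si](C)(C)C(C)(C)C)c(OC)c2ccccc12 | intermediate
19 | (3E)-5-(1,4-dimethoxy-3-methylnaphthalen-2-yl)-3-methylpent-3-en-1-ol | COc1c(C)c(C/C=C(\C)CCO)c(OC)c2ccccc12 | intermediate
20 | 2-[(2E)-5-iodo-3-methylpent-2-en-1-yl]-1,4-dimethoxy-3-methylnaphthalene | COc1c(C)c(C/C=C(\C)CCI)c(OC)c2ccccc12 | intermediate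
21 | dimethyl[(1E,5E,9E,13E,17E,22R)-2,6,10,14,18,22,26-heptamethylheptacosa-1,5,9,13,17,25-hexaen-1-yl]alumane | CC(C)=CCC[C@H](C)CCC/C(C)=C/CC/C(C)=C/CC/C(C)=C/CC/C(C)=C/CC/C(C)=C/[Al](C)C | intermediate
22 | bromo[(1E,5E,9E,13E,17E,22R)-2,6,10,14,18,22,26-heptamethylheptacosa-1,5,9,13,17,25-hexaen-1-yl]zinc | CC(C)=CCC[C@H](C)CCC/C(C)=C/CC/C(C)=C/CC/C(C)=C/CC/C(C)=C/CC/C(C)=C/[Zn]Br | intermediate
23 | 2-[(2E,6E,10E,14E,18E,22E,27R)-3,7,11,15,19,23,27,31-octamethyldotriaconta-2,6,10,14,18,22,30-heptaen-1-yl]-1,4-dimethoxy-3-methylnaphthalene | CC(C)=CCC[C@H](C)CCC/C(C)=C/CC/C(C)=C/CC/C(C)=C/CC/C(C)=C/CC/C(C)=C/CC/C(C)=C/Cc1c(C)c(OC)c2ccccc2c1OC | intermediate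
24 | 2-[(2E,6E,10E,14E,18E,22E,27R)-3,7,11,15,19,23,27,31-octamethyldotriaconta-2,6,10,14,18,22,30-heptaen-1-yl]-3-methylnaphthalene-1,4-dione | CC(C)=CCC[C@H](C)CCC/C(C)=C/CC/C(C)=C/CC/C(C)=C/CC/C(C)=C/CC/C(C)=C/CC/C(C)=C/CC1=C(C)C(=O)c2ccccc2C1=O | target

**Step count and risks**

Total step count: 13. Longest linear sequence: 8 (steps 1 to 6, then 12 and 13).

Steps most likely to fail:

1. Step 12. β-Hydride elimination of the homoallylpalladium intermediate, protodemetalation of the alkenylmetal, or methyl transfer from residual methylaluminium species may outrun the alkenyl–alkyl reductive elimination. The fallback reverses the polarity of the same bond and sets out from 11 and 20. Methylalumination of 11 as before gives 21, which is quenched with I2 (THF, −30 °C) to the alkenyl iodide F1. Separately, activated zinc dust (1,2-dibromoethane/Me3SiCl, THF/DMA, 40 °C) inserts into the C–I bond of 20 to give the homoallylzinc iodide F2. Negishi coupling of F1 with F2 (Pd(PPh3)4, THF/DMF, rt) would place oxidative addition at the sp2 C–I bond and keep the alkylpalladium species short-lived. The fallback comes back to the route at 23.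

2. Step 3. Site selectivity may be poor (ene attack at the three internal trisubstituted alkenes or at the propargylic CH2), and over-oxidation to the enal may occur. The fallback sets out from 5 and builds the same E allylic alcohol by degradation and re-olefination of the terminal alkene. NBS in THF/H2O at 0 °C should give the terminal bromohydrin F3; NaH in THF closes it to the epoxide F4; H5IO6 in THF/Et2O/H2O cleaves this to the aldehyde F5; an E-selective Wittig reaction with Ph3P=C(CH3)CO2Et in CH2Cl2 gives the enoate F6; i-Bu2AlH in CH2Cl2 at −78 °C reduces the ester. The fallback comes back to the route at 6.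

3. Step 5. The organocopper intermediate may attack the allylic bromide at the γ carbon (giving a branched isomer with a 1,1-disubstituted alkene), and the Grignard reagent may homocouple. The fallback sets out from 8 and uses a sulfone-stabilised carbanion, which alkylates allylic bromides only by direct displacement. PhSO2Na in DMF converts 8 into the sulfone F7; deprotonation (n-BuLi, THF/DMPU, −78 °C) and addition of 7 give the alkylated sulfone F8 as a mixture of epimers at the sulfonyl-bearing carbon; reductive desulfonylation (Na(Hg), Na2HPO4, MeOH/THF, −20 °C) removes the auxiliary group. The fallback comes back to the route at 10.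

**Further compounds**

F1 | step 12 | (1E,5E,9E,13E,17E,22R)-1-iodo-2,6,10,14,18,22,26-heptamethylheptacosa-1,5,9,13,17,25-hexaene | CC(C)=CCC[C@H](C)CCC/C(C)=C/CC/C(C)=C/CC/C(C)=C/CC/C(C)=C/CC/C(C)=C/I
F2 | step 12 | [(3E)-5-(1,4-dimethoxy-3-methylnaphthalen-2-yl)-3-methylpent-3-en-1-yl](iodo)zinc | COc1c(C)c(C/C=C(\C)CC[Zn]I)c(OC)c2ccccc12
F3 | step 3 | (6E,10E,14E)-3-bromo-2,6,10,14-tetramethyl-19-(trimethylsilyl)nonadeca-6,10,14-trien-18-yn-2-ol (racemic at C3) | CC(C)(O)C(Br)CC/C(C)=C/CC/C(C)=C/CC/C(C)=C/CCC#C[Si](C)(C)C
F4 | step 3 | trimethyl[(5E,9E,13E)-16-(3,3-dimethyloxiran-2-yl)-6,10,14-trimethylhexadeca-5,9,13-trien-1-yn-1-yl]silane (racemic) | CC1(C)OC1CC/C(C)=C/CC/C(C)=C/CC/C(C)=C/CCC#C[Si](C)(C)C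
F5 | step 3 | (4E,8E,12E)-4,8,12-trimethyl-17-(trimethylsilyl)heptadeca-4,8,12-trien-16-ynal | O=CCC/C(C)=C/CC/C(C)=C/CC/C(C)=C/CCC#C[Si](C)(C)C
F6 | step 3 | ethyl (2E,6E,10E,14E)-2,6,10,14-tetramethyl-19-(trimethylsilyl)nonadeca-2,6,10,14-tetraen-18-ynoate | CCOC(=O)/C(C)=C/CC/C(C)=C/CC/C(C)=C/CC/C(C)=C/CCC#C[Si](C)(C)C
F7 | step 5 | {[(3S)-3,7-dimethyloct-6-en-1-yl]sulfonyl}benzene | CC(C)=CCC[C@H](C)CCS(=O)(=O)c1ccccc1
F8 | step 5 | trimethyl[(5E,9E,13E,17E,22S)-6,10,14,18,22,26-hexamethyl-20-(phenylsulfonyl)heptacosa-5,9,13,17,25-pentaen-1-yn-1-yl]silane (C20 epimers; C22 has the same spatial arrangement as in 10) | CC(C)=CCC[C@H](C)CC(C/C(C)=C/CC/C(C)=C/CC/C(C)=C/CC/C(C)=C/CCC#C[Si](C)(C)C)S(=O)(=O)c1ccccc1
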